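**Plan**

- Ring numbering used here: C1 is the quaternary carbinol that carries the tridecanoyl group, C2 is CH(OH), C3=C4 is the alkene, C5 is CH(OAc). Oxygen on C2, C1 and C5 together with the C3=C4 alkene is the pattern of an oxidised 2-furylcarbinol (carbinol carbon = C1, furan carbons = C2 to C5) that lacks only the C1–C5 ring bond.
- Retrosynthesis: the side-chain C=O goes back to a 4-methoxybenzyl-protected carbinol and C2–OH to a ketone. The C1–C5 bond is then cut (aldol) to an Achmatowicz pyranone, the C1–C2 bond to furan plus (S)-2-(4-methoxybenzyloxy)tetradecanal, and the chain to (S)-glycidyl trityl ether plus undecylmagnesium bromide.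
- Forward: the chain is joined by epoxide opening and furan is added. The furan is expanded to the pyranone, which is contracted to the cyclopentenone (the only carbocycle). Acetylation, ketone reduction and side-chain oxidation follow.
- Stereochemistry: the glycidyl stereocentre becomes the side-chain ether carbon. It directs the aldol that sets C1 and C5 (hydroxyls trans) and makes the two possible ring senses diastereomeric. C2 comes from hydride attack anti to the side chain. The auxiliary centre is finally oxidised to the ketone.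
- The triol core is meso, so the absolute configuration lies only in which of the two cis secondary oxygens carries the acetate. Acetylating the aldol hydroxyl before the ketone is reduced fixes this.

Key step: step 7

Assumption: the (S)-ether carbon steers the ring closure mainly to the (4S,5S)-cyclopentenone, and the relative configuration of ring and side chain is confirmed (crystal structure or nOe study of a cyclic derivative) before that isomer is carried on.

**Route**

Step 1
Reactants: 1 (S)-glycidyl trityl ether; 2 undecylmagnesium bromide (commercial solution)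
Product: 3 (2S)-1-(triphenylmethoxy)tetradecan-2-ol
Conditions: CuI (10 mol%), THF, −30 °C to 0 °C; aq NH4Cl
Reagents that add atoms: none
Why: Copper-catalysed Grignard opening of a terminal epoxide is an SN2 attack at the unsubstituted carbon, so the dodecyl chain is completed while the stereocentre of 1 passes unchanged into 3.

Step 2
Reactants: 3 (2S)-1-(triphenylmethoxy)tetradecan-2-ol
Product: 4 (2S)-2-[(4-methoxybenzyl)oxy]-1-(triphenylmethoxy)tetradecane
Conditions: NaH, 4-methoxybenzyl chloride, Bu4NI (cat.), DMF, 0 °C to rt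
Reagents that add atoms: 4-methoxybenzyl chloride, COc1ccc(CCl)cc1
Why: Williamson etherification of the sodium alkoxide with the benzylic chloride under iodide catalysis is routine for secondary alcohols, and the trityl ether is inert to base.

Step 3
Reactants: 4 (2S)-2-[(4-methoxybenzyl)oxy]-1-(triphenylmethoxy)tetradecane
Product: 5 (2S)-2-[(4-methoxybenzyl)oxy]tetradecan-1-ol
Conditions: TsOH·H2O (cat.), MeOH–CH2Cl2 (1:1), rt
Reagents that add atoms: none
Why: Acid-catalysed methanolysis (SN1 through the trityl cation) removes the trityl ether far faster than the 4-methoxybenzyl ether can ionise, so only the primary hydroxyl is set free.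

Step 4
Reactants: 5 (2S)-2-[(4-methoxybenzyl)oxy]tetradecan-1-ol
Product: 6 (2S)-2-[(4-methoxybenzyl)oxy]tetradecanal
Conditions: Dess–Martin periodinane, pyridine, CH2Cl2, 0 °C to rt; used crude
Reagents that add atoms: none
Why: Dess–Martin oxidation under buffered non-enolising conditions should deliver the configurationally labile α-alkoxy aldehyde without epimerisation, and it is used at once without silica purification.

Step 5
Reactants: 6 (2S)-2-[(4-methoxybenzyl)oxy]tetradecanal; 7 furan
Product: 9 (2S)-1-(furan-2-yl)-2-[(4-methoxybenzyl)oxy]tetradecan-1-ol as both C1 epimers, via 2-furyllithium 8 (not isolated)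
Conditions: furan, n-BuLi, THF, 0 °C; then 6, −78 °C; aq NH4Cl
Reagents that add atoms: none
Why: Lithiation of furan at C2 and 1,2-addition of the organolithium to the aldehyde at low temperature is standard, and the configuration of the new carbinol is immaterial because this carbon becomes trigonal in step 7.

Step 6
Reactants: 9 (2S)-1-(furan-2-yl)-2-[(4-methoxybenzyl)oxy]tetradecan-1-ol
Product: 10 6-hydroxy-2-[(1S)-1-[(4-methoxybenzyl)oxy]tridecyl]-2H-pyran-3(6H)-one (epimers at C2 and C6)
Conditions: NBS (1.05 equiv), NaHCO3, THF–H2O (4:1), 0 °C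
Reagents that add atoms: water, O
Why: Achmatowicz rearrangement, in which bromonium-induced hydration of the furan gives the cis-enedione that the carbinol oxygen captures as the pyranone lactol, and one equivalent of NBS at 0 °C should consume the furan well before the anisyl ring reacts.

Step 7
Reactants: 10 6-hydroxy-2-[(1S)-1-[(4-methoxybenzyl)oxy]tridecyl]-2H-pyran-3(6H)-one
Product: 12 (4S,5S)-4,5-dihydroxy-5-[(1S)-1-[(4-methoxybenzyl)oxy]tridecyl]cyclopent-2-en-1-one, via open-chain (Z)-keto-enal 11 (not isolated)
Conditions: Et3N (0.5 equiv), DMF, 0 °C to rt; chromatographic separation of diastereomers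
Reagents that add atoms: none
Why: Triethylamine sets up the ring–chain tautomerism of lactol 10 to the (Z)-keto-enal 11, the α-hydroxy ketone of 11 enolises toward the former pyranone C2 to an enediolate, and this carbon adds to the aldehyde that the Z alkene holds beside it, forming the C1–C5 bond of the target ring. The closest known reaction type is the amine-mediated isomerisation of Achmatowicz pyranones to trans-4,5-dihydroxycyclopent-2-enones. The cyclopentenone closes in a 5-(enolendo)-exo-trig aldol, both enediolate carbons lying inside the new ring, the same mode by which cis-enediones and 1,4-diketones are known to give cyclopentenones. Of the two new stereocentres, the secondary carbinol (C5 of the target ring) is expected to carry its hydroxyl trans to the quaternary hydroxyl as in the known isomerisations, with retro-aldol equilibration available to correct a cis isomer, while the quaternary carbon (C1) takes its absolute sense from the (S)-ether carbon, whose C–H bond lies in the enediolate plane (allylic 1,3-strain) so that the aldehyde adds anti to the dodecyl chain. The step needs the aldol to outrun E1cB loss of the β-arylmethoxy group and oxidopyrylium formation, which the poor alkoxide leaving group, the free (unacylated) lactol and the mildness of the amine should secure. Both C2 and C6 epimers of 10 converge, because C2 becomes trigonal and C6 becomes the aldehyde.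

Step 8
Reactants: 12 (4S,5S)-4,5-dihydroxy-5-[(1S)-1-[(4-methoxybenzyl)oxy]tridecyl]cyclopent-2-en-1-one
Product: 13 (1S,5R)-5-hydroxy-5-[(1S)-1-[(4-methoxybenzyl)oxy]tridecyl]-4-oxocyclopent-2-en-1-yl acetate
Conditions: Ac2O, pyridine, DMAP (cat.), CH2Cl2, 0 °C
Reagents that add atoms: acetic anhydride, CC(=O)OC(C)=O
Why: DMAP-catalysed acylation should take the secondary allylic hydroxyl and leave the congested tertiary one, and capping the β-hydroxyl also ends the reversibility of the aldol.

Step 9
Reactants: 13 (1S,5R)-5-hydroxy-5-[(1S)-1-[(4-methoxybenzyl)oxy]tridecyl]-4-oxocyclopent-2-en-1-yl acetate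
Product: 14 (1S,4R,5R)-4,5-dihydroxy-5-[(1S)-1-[(4-methoxybenzyl)oxy]tridecyl]cyclopent-2-en-1-yl acetate
Conditions: NaBH4, CeCl3·7H2O, MeOH, −78 °C
Reagents that add atoms: none
Why: Luche reduction gives 1,2-reduction of the enone at −78 °C without touching the acetate, and hydride should enter on the ring face that carries only the tertiary hydroxyl, anti to the side chain and the acetoxy group, which places the new hydroxyl trans to the tertiary one (4R).

Step 10
Reactants: 14 (1S,4R,5R)-4,5-dihydroxy-5-[(1S)-1-[(4-methoxybenzyl)oxy]tridecyl]cyclopent-2-en-1-yl acetate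
Product: 15 (1S,4R,5R)-5-hydroxy-5-[(1S)-1-[(4-methoxybenzyl)oxy]tridecyl]-4-[(triethylsilyl)oxy]cyclopent-2-en-1-yl acetate
Conditions: TESOTf (1.1 equiv), 2,6-lutidine, CH2Cl2, −78 °C
Reagents that add atoms: triethylsilyl trifluoromethanesulfonate, CC[Si](CC)(CC)OS(=O)(=O)C(F)(F)F
Why: Silylation with the silyl triflate and a hindered pyridine base at −78 °C distinguishes the secondary from the tertiary hydroxyl and is too weakly basic to move the acetyl group.

Step 11
Reactants: 15 (1S,4R,5R)-5-hydroxy-5-[(1S)-1-[(4-methoxybenzyl)oxy]tridecyl]-4-[(triethylsilyl)oxy]cyclopent-2-en-1-yl acetate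
Product: 16 (1S,4R,5R)-5-hydroxy-5-[(1S)-1-hydroxytridecyl]-4-[(triethylsilyl)oxy]cyclopent-2-en-1-yl acetate
Conditions: DDQ, CH2Cl2–pH 7 phosphate buffer (10:1), 0 °C
Reagents that add atoms: none
Why: Oxidative cleavage of the 4-methoxybenzyl ether by DDQ (hydride abstraction, then hydrolysis of the oxocarbenium ion) tolerates the silyl ether, the acetate and the alkene, and the water-rich buffered medium should outcompete the hindered tertiary hydroxyl for the cation.

Step 12
Reactants: 16 (1S,4R,5R)-5-hydroxy-5-[(1S)-1-hydroxytridecyl]-4-[(triethylsilyl)oxy]cyclopent-2-en-1-yl acetate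
Product: 17 (1S,4R,5R)-5-hydroxy-5-tridecanoyl-4-[(triethylsilyl)oxy]cyclopent-2-en-1-yl acetate
Conditions: Dess–Martin periodinane, pyridine, CH2Cl2, 0 °C to rt
Reagents that add atoms: none
Why: Dess–Martin oxidation of the only free secondary hydroxyl gives the α-hydroxy ketone, normally without cleaving a tertiary/secondary glycol, and thereby erases the auxiliary stereocentre.

Step 13
Reactants: 17 (1S,4R,5R)-5-hydroxy-5-tridecanoyl-4-[(triethylsilyl)oxy]cyclopent-2-en-1-yl acetate
Product: 18 (1S,4R,5S)-4,5-dihydroxy-5-tridecanoylcyclopent-2-en-1-yl acetate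
Conditions: HF·pyridine, pyridine, THF, 0 °C
Reagents that add atoms: none
Why: Fluoride-induced desilylation with buffered HF·pyridine is weakly acidic, so the Si–O bond is cleaved without the basic conditions that would allow acetyl migration to the cis hydroxyl (which would racemise the meso-derived core) or retro-aldol opening of the β-hydroxy ketone.

**Compound list**

1 | (S)-glycidyl trityl ether, (2S)-2-[(triphenylmethoxy)methyl]oxirane | C(c1ccccc1)(c1ccccc1)(c1ccccc1)OC[C@@H]1CO1 | starting material
2 | undecylmagnesium bromide | CCCCCCCCCCC[Mg]Br | starting material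
3 | (2S)-1-(triphenylmethoxy)tetradecan-2-ol | CCCCCCCCCCCC[C@H](O)COC(c1ccccc1)(c1ccccc1)c1ccccc1 | intermediate
4 | (2S)-2-[(4-methoxybenzyl)oxy]-1-(triphenylmethoxy)tetradecane | CCCCCCCCCCCC[C@H](OCc1ccc(OC)cc1)COC(c1ccccc1)(c1ccccc1)c1ccccc1 | intermediate
5 | (2S)-2-[(4-methoxybenzyl)oxy]tetradecan-1-ol | CCCCCCCCCCCC[C@H](OCc1ccc(OC)cc1)CO | intermediate
6 | (2S)-2-[(4-methoxybenzyl)oxy]tetradecanal | CCCCCCCCCCCC[C@H](OCc1ccc(OC)cc1)C=O | intermediate
7 | furan | c1ccoc1 | starting material
8 | 2-furyllithium | [Li]c1ccco1 | intermediate (not isolated)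
9 | (2S)-1-(furan-2-yl)-2-[(4-methoxybenzyl)oxy]tetradecan-1-ol, both C1 epimers | CCCCCCCCCCCC[C@H](OCc1ccc(OC)cc1)C(O)c1ccco1 | intermediate
10 | 6-hydroxy-2-[(1S)-1-[(4-methoxybenzyl)oxy]tridecyl]-2H-pyran-3(6H)-one, epimers at C2 and C6 | CCCCCCCCCCCC[C@H](OCc1ccc(OC)cc1)C1OC(O)C=CC1=O | intermediate
11 | (2Z,6S)-5-hydroxy-6-[(4-methoxybenzyl)oxy]-4-oxooctadec-2-enal, C5 epimers | CCCCCCCCCCCC[C@H](OCc1ccc(OC)cc1)C(O)C(=O)/C=C\C=O | intermediate (not isolated)
12 | (4S,5S)-4,5-dihydroxy-5-[(1S)-1-[(4-methoxybenzyl)oxy]tridecyl]cyclopent-2-en-1-one | CCCCCCCCCCCC[C@H](OCc1ccc(OC)cc1)[C@]1(O)C(=O)C=C[C@@H]1O | intermediate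
13 | (1S,5R)-5-hydroxy-5-[(1S)-1-[(4-methoxybenzyl)oxy]tridecyl]-4-oxocyclopent-2-en-1-yl acetate | CCCCCCCCCCCC[C@H](OCc1ccc(OC)cc1)[C@]1(O)C(=O)C=C[C@@H]1OC(C)=O | intermediate
14 | (1S,4R,5R)-4,5-dihydroxy-5-[(1S)-1-[(4-methoxybenzyl)oxy]tridecyl]cyclopent-2-en-1-yl acetate | CCCCCCCCCCCC[C@H](OCc1ccc(OC)cc1)[C@]1(O)[C@H](O)C=C[C@@H]1OC(C)=O | intermediate
15 | (1S,4R,5R)-5-hydroxy-5-[(1S)-1-[(4-methoxybenzyl)oxy]tridecyl]-4-[(triethylsilyl)oxy]cyclopent-2-en-1-yl acetate | CCCCCCCCCCCC[C@H](OCc1ccc(OC)cc1)[C@]1(O)[C@H](O[Si](CC)(CC)CC)C=C[C@@H]1OC(C)=O | intermediate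
16 | (1S,4R,5R)-5-hydroxy-5-[(1S)-1-hydroxytridecyl]-4-[(triethylsilyl)oxy]cyclopent-2-en-1-yl acetate | CCCCCCCCCCCC[C@H](O)[C@]1(O)[C@H](O[Si](CC)(CC)CC)C=C[C@@H]1OC(C)=O | intermediate
17 | (1S,4R,5R)-5-hydroxy-5-tridecanoyl-4-[(triethylsilyl)oxy]cyclopent-2-en-1-yl acetate | CCCCCCCCCCCCC(=O)[C@]1(O)[C@H](O[Si](CC)(CC)CC)C=C[C@@H]1OC(C)=O | intermediate
18 | (1S,4R,5S)-4,5-dihydroxy-5-tridecanoylcyclopent-2-en-1-yl acetate | CCCCCCCCCCCCC(=O)[C@]1(O)[C@H](O)C=C[C@@H]1OC(C)=O | target

**Step count**

Total steps: 13. Longest linear sequence: 13 steps (1 to 18); furan 7 enters in step 5.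

**Steps most likely to fail**

Step 7. The enediolate may be attacked on both faces, or mainly on the face opposite to the one assumed, so that much of the material closes to the trans-diol of opposite ring sense. The fallback sets out from 10 and comes back at 15. The second diastereomer, the (4R,5R) trans-diol cyclopentenone F1, is separated from 12. Because the triol core of the target is meso, it is advanced by exchanging the order of the two oxygen-capping steps. Its secondary hydroxyl is silylated first (TESOTf, 2,6-lutidine, CH2Cl2, −78 °C) to give the 4-O-triethylsilyl enone F2. Luche reduction (NaBH4, CeCl3·7H2O, MeOH, −78 °C), again from the face of the tertiary hydroxyl, gives the allylic alcohol F3. Acetylation of the new secondary hydroxyl (Ac2O, pyridine, DMAP) then gives 15 itself. Either facial outcome of the aldol therefore feeds the same intermediate, and a cis-diol isomer is returned to the equilibrium by renewed exposure to the amine.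

Step 11. The benzylic oxocarbenium ion formed by DDQ may be captured by the neighbouring tertiary hydroxyl (cyclic 4-methoxybenzylidene acetal, then a benzoate on further oxidation) instead of by water. The fallback sets out from 15 and comes back at 18. The tertiary hydroxyl is capped first (TMSOTf, 2,6-lutidine, CH2Cl2, 0 °C) to give the mixed bis-silyl ether F4. DDQ in wet CH2Cl2 can then only give the side-chain alcohol F5. Dess–Martin oxidation gives the bis-silylated ketone F6 with no free glycol present, which also removes the risk of glycol cleavage in step 12. HF·pyridine in THF removes both silyl groups to give 18.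

Step 9. Hydride may enter from the wrong ring face, or methoxide formed in the methanolic borohydride medium may cleave or shift the acetate. The fallback sets out from 13 and comes back at 14 and makes no compound outside the list (entry F0). External hydride attack is replaced by intramolecular delivery: Me4NBH(OAc)3 in MeCN–AcOH at −20 °C exchanges the tertiary hydroxyl onto boron and delivers hydride to the carbonyl from that hydroxyl's own face. This should give the same trans-diol 14 in an acidic, non-nucleophilic medium that leaves the acetate in place.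

**Further compounds**

F1 | step 7 | (4R,5R)-4,5-dihydroxy-5-[(1S)-1-[(4-methoxybenzyl)oxy]tridecyl]cyclopent-2-en-1-one | CCCCCCCCCCCC[C@H](OCc1ccc(OC)cc1)[C@@]1(O)C(=O)C=C[C@H]1O
F2 | step 7 | (4R,5S)-5-hydroxy-5-[(1S)-1-[(4-methoxybenzyl)oxy]tridecyl]-4-[(triethylsilyl)oxy]cyclopent-2-en-1-one | CCCCCCCCCCCC[C@H](OCc1ccc(OC)cc1)[C@@]1(O)C(=O)C=C[C@H]1O[Si](CC)(CC)CC
F3 | step 7 | (1S,2S,5R)-1-[(1S)-1-[(4-methoxybenzyl)oxy]tridecyl]-5-[(triethylsilyl)oxy]cyclopent-3-ene-1,2-diol | CCCCCCCCCCCC[C@H](OCc1ccc(OC)cc1)[C@@]1(O)[C@@H](O)C=C[C@H]1O[Si](CC)(CC)CC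
F4 | step 11 | (1S,4R,5R)-5-[(1S)-1-[(4-methoxybenzyl)oxy]tridecyl]-4-[(triethylsilyl)oxy]-5-[(trimethylsilyl)oxy]cyclopent-2-en-1-yl acetate | CCCCCCCCCCCC[C@H](OCc1ccc(OC)cc1)[C@]1(O[Si](C)(C)C)[C@H](O[Si](CC)(CC)CC)C=C[C@@H]1OC(C)=O
F5 | step 11 | (1S,4R,5R)-5-[(1S)-1-hydroxytridecyl]-4-[(triethylsilyl)oxy]-5-[(trimethylsilyl)oxy]cyclopent-2-en-1-yl acetate | CCCCCCCCCCCC[C@H](O)[C@]1(O[Si](C)(C)C)[C@H](O[Si](CC)(CC)CC)C=C[C@@H]1OC(C)=O
F6 | step 11 | (1S,4R,5R)-5-tridecanoyl-4-[(triethylsilyl)oxy]-5-[(trimethylsilyl)oxy]cyclopent-2-en-1-yl acetate | CCCCCCCCCCCCC(=O)[C@]1(O[Si](C)(C)C)[C@H](O[Si](CC)(CC)CC)C=C[C@@H]1OC(C)=O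
F0 | step 9 | none | none
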